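**Plan**

- Enabling feature: each quinone ring is a four-carbon run C(=O)–C(CH3)=C(OH)–C(=O) (the pattern of a 3-alkoxy-4-methylcyclobutenedione) closed by two carbons, the phenethyl-bearing carbon and the axis carbon. These four carbons of the two rings form one 1,3-diene C(R)=CH–CH=C(R), whose central bond is the biquinone axis; the molecule is C2-symmetric.
- Retrosynthetic cuts in each ring: (a) axis carbon to the C=O next to C–CH3 (6π closure of a dienylketene); (b) phenethyl-bearing carbon to the C=O next to C–OH (vinyllithium plus cyclobutenedione); (c) the ring C–CH3 bond (MeLi plus dimethyl squarate). The axis bond is never cut.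
- Forward: dimethyl squarate gives the methoxy-methyl-cyclobutenedione; two molecules of 4-phenylbut-1-yne are joined to the 1,3-diyne, which gives the tellurophene and then the 1,4-dilithiodiene; twofold addition joins the halves.
- One thermolysis then opens both temporary four-membered rings and closes both quinone rings (the phenyl rings are bought; the quinone rings arise last and together); oxidation and O-demethylation finish.
- Stereochemistry: the target has no stereocentre. The cis,cis diene geometry is fixed by the tellurophene ring, and the carbinol centres of the precursor are erased.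

Key step: step 5

Assumption: the target SMILES defines no stereocentre and no configuration of the biquinone axis, so the axis is made without stereocontrol (as the racemate if it is configurationally stable).

**Step 1**
Reactants: 1 dimethyl squarate (3,4-dimethoxycyclobut-3-ene-1,2-dione)
Product: 3 3-methoxy-4-methylcyclobut-3-ene-1,2-dione, via tertiary alcohol 2 (not isolated)
Conditions: MeLi, THF, −78 °C; aq HCl quench; then conc. HCl (cat.), CH2Cl2, rt
Reagents that add atoms: methyllithium, C[Li]
Why: 1,2-addition of MeLi to one squarate carbonyl, followed by acid-catalysed ionisation of the tertiary allylic alcohol, water capture at the methoxy-bearing terminus and loss of methanol (the standard squarate to 3-alkoxy-4-alkylcyclobutenedione transposition), should give 3.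

**Step 2**
Reactants: 4 4-phenylbut-1-yne (2 equiv)
Product: 5 1,8-diphenylocta-3,5-diyne
Conditions: CuCl (10 mol %), TMEDA, O2 (1 atm), acetone, rt
Reagents that add atoms: 4-phenylbut-1-yne (the second molecule of 4, joined to the first), C#CCCc1ccccc1
Why: Glaser–Hay oxidative homocoupling should join two molecules of the terminal alkyne through their copper acetylides (two alkynes and half an equivalent of O2 give the diyne and water), and the new central C–C bond of the diyne is the future biquinone axis.

**Step 3**
Reactants: 5 1,8-diphenylocta-3,5-diyne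
Product: 6 2,5-bis(2-phenylethyl)tellurophene
Conditions: Te, NaBH4, EtOH/H2O, reflux, N2; then 5, THF, reflux
Reagents that add atoms: tellurium, [Te] (converted in the flask by NaBH4 into Na2Te, [Na+].[Na+].[Te-2], which delivers it)
Why: anti-addition of telluride to an outer diyne carbon followed by 5-endo-dig closure onto the second alkyne (the classical tellurophene synthesis from 1,3-diynes) should place tellurium on both phenethyl-bearing carbons and lock the cis,cis diene geometry.

**Step 4**
Reactants: 6 2,5-bis(2-phenylethyl)tellurophene; 3 3-methoxy-4-methylcyclobut-3-ene-1,2-dione (2.5 equiv)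
Product: 8 4,4'-[(3Z,5Z)-1,8-diphenylocta-3,5-diene-3,6-diyl]bis(4-hydroxy-3-methoxy-2-methylcyclobut-2-en-1-one) (mixture of diastereomers at the two carbinol carbons), via dilithiodiene 7 (not isolated)
Conditions: n-BuLi (2.1 equiv), THF, −78 °C → −20 °C; then added to 3, THF, −78 °C; aq NH4Cl
Reagents that add atoms: none
Why: twofold tellurium–lithium exchange (through tellurium ate complexes, with retention of alkene geometry) should open the tellurophene to the 1,4-dilithiodiene, and each vinyllithium should then add 1,2 to the ketone-like carbonyl of one molecule of 3 (the one beside the methoxy-bearing carbon, not the vinylogous-ester carbonyl), so that two molecules of 3 are taken up; inverse addition into excess 3 favours the second intermolecular addition, and the two carbinol centres form without control because they are erased in step 5.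

**Step 5**
Reactants: 8 4,4'-[(3Z,5Z)-1,8-diphenylocta-3,5-diene-3,6-diyl]bis(4-hydroxy-3-methoxy-2-methylcyclobut-2-en-1-one)
Product: 11 4,4'-dimethoxy-5,5'-dimethyl-2,2'-bis(2-phenylethyl)-[1,1'-bi(cyclohexa-1,4-dien-1-yl)]-3,3',6,6'-tetrone, via bis(dienylketene) 9 (not isolated), via bis-hydroquinone 10 (not isolated)
Conditions: p-xylene (degassed), reflux; then Ag2O, rt
Reagents that add atoms: none
Why: On heating, each 4-hydroxycyclobutenone of 8 should open in a 4-electron conrotatory process with the hydroxyl turning outward, which places the alkenyl arm cis to the ketene in 9; the ketene carbon (the former ring C=O beside C–CH3) then bonds to the CH terminus of the diene bridge in a 6-electron electrocyclisation, tautomerisation gives the hydroquinone ring of 10, and Ag2O dehydrogenates it to the quinone. The closest known reaction type is the Moore–Liebeskind ring expansion of 4-alkenyl-4-hydroxycyclobutenones to hydroquinones and quinones, used here in two directions on one diene. Both six-membered rings close in the same mode, a thermal 6π-electrocyclisation (ketene carbon to alkene CH carbon), one at each end of the bridge, the second closure being the last ring of the skeleton; the central CH–CH bond of the diene becomes the tetra-ortho-substituted axis without any aryl–aryl coupling. No stereocentre is created: the two carbinol centres of 8 become carbonyl carbons and the axis forms without control. The step needs periselectivity for the 6π closure over an 8π closure of the cis,cis-tetraenyl ketene onto the far, fully substituted diene carbon; this is secured by the steric block at that terminus and by the irreversible aromatisation that drains the reversible equilibria, while the regiochemistry (CH3 para to phenethyl, oxygen para to the axis) is fixed by the connectivity of 8.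

**Step 6**
Reactants: 11 4,4'-dimethoxy-5,5'-dimethyl-2,2'-bis(2-phenylethyl)-[1,1'-bi(cyclohexa-1,4-dien-1-yl)]-3,3',6,6'-tetrone
Product: 12 4,4'-dihydroxy-5,5'-dimethyl-2,2'-bis(2-phenylethyl)-[1,1'-bi(cyclohexa-1,4-dien-1-yl)]-3,3',6,6'-tetrone
Conditions: 1 M NaOH (aq), MeOH/THF, 0 °C → rt, Ar; then 1 M HCl
Reagents that add atoms: sodium hydroxide, [Na+].[OH-]
Why: addition–elimination of hydroxide at the methoxy-bearing carbon of each vinylogous ester (the classical saponification of a 2-methoxyquinone to a 2-hydroxyquinone) should release the two enolic hydroxyls; the fully substituted rings offer no free Michael position and acidification returns the neutral hydroxyquinone.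

**Compound list**

1 | dimethyl squarate (3,4-dimethoxycyclobut-3-ene-1,2-dione) | COC1=C(OC)C(=O)C1=O | starting material
2 | 4-hydroxy-2,3-dimethoxy-4-methylcyclobut-2-en-1-one (racemic) | COC1=C(OC)C(C)(O)C1=O | intermediate
3 | 3-methoxy-4-methylcyclobut-3-ene-1,2-dione | COC1=C(C)C(=O)C1=O | intermediate
4 | 4-phenylbut-1-yne | C#CCCc1ccccc1 | starting material
5 | 1,8-diphenylocta-3,5-diyne | C(Cc1ccccc1)C#CC#CCCc1ccccc1 | intermediate
6 | 2,5-bis(2-phenylethyl)tellurophene | C(Cc1ccccc1)C1=CC=C(CCc2ccccc2)[Te]1 | intermediate
7 | 3,6-dilithio-1,8-diphenylocta-3,5-diene, each lithium cis to the central C–C bond (3E,5E by the sequence rule) | [Li]/C(CCc1ccccc1)=C\C=C(/[Li])CCc1ccccc1 | intermediate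
8 | 4,4'-[(3Z,5Z)-1,8-diphenylocta-3,5-diene-3,6-diyl]bis(4-hydroxy-3-methoxy-2-methylcyclobut-2-en-1-one), mixture of diastereomers at the two carbinol carbons | CC1=C(OC)C(O)(/C(CCc2ccccc2)=C\C=C(\CCc2ccccc2)/C2(O)C(OC)=C(C)C2=O)C1=O | intermediate
9 | (3Z,5Z,7Z,9Z)-4,9-dihydroxy-3,10-dimethoxy-2,11-dimethyl-5,8-bis(2-phenylethyl)dodeca-1,3,5,7,9,11-hexaene-1,12-dione (bis(dienylketene); the two ends may open one after the other) | O=C=C(C)/C(OC)=C(O)\C(CCc1ccccc1)=C/C=C(CCc1ccccc1)\C(O)=C(OC)/C(C)=C=O | intermediate
10 | 4,4'-dimethoxy-5,5'-dimethyl-2,2'-bis(2-phenylethyl)-[1,1'-biphenyl]-3,3',6,6'-tetrol | COc1c(C)c(O)c(-c2c(O)c(C)c(OC)c(O)c2CCc2ccccc2)c(CCc2ccccc2)c1O | intermediate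
11 | 4,4'-dimethoxy-5,5'-dimethyl-2,2'-bis(2-phenylethyl)-[1,1'-bi(cyclohexa-1,4-dien-1-yl)]-3,3',6,6'-tetrone | COC1=C(C)C(=O)C(C2=C(CCc3ccccc3)C(=O)C(OC)=C(C)C2=O)=C(CCc2ccccc2)C1=O | intermediate
12 | 4,4'-dihydroxy-5,5'-dimethyl-2,2'-bis(2-phenylethyl)-[1,1'-bi(cyclohexa-1,4-dien-1-yl)]-3,3',6,6'-tetrone | CC1=C(O)C(=O)C(CCc2ccccc2)=C(C2=C(CCc3ccccc3)C(=O)C(O)=C(C)C2=O)C1=O | target

**Totals**

Total step count: 6. Longest linear sequence: 5 steps (4 → 5 → 6 → 8 → 11 → 12).

**Steps most likely to fail**

1. Step 5. The risk is loss of periselectivity (8π closure of the tetraenyl ketene instead of 6π closure) or stalling of the second ring closure through crowding at the nascent axis. The fallback closes each ring separately and makes the axis afterwards; it sets out from 3 and returns at 11. 2-Bromo-4-phenylbut-1-ene is lithiated with t-BuLi (Et2O, −78 °C) to 2-lithio-4-phenylbut-1-ene F1, which adds to 3 to give 4-hydroxy-3-methoxy-2-methyl-4-(4-phenylbut-1-en-2-yl)cyclobut-2-en-1-one F2. Thermolysis (toluene, reflux) should give, by the same ring expansion but with a single alkene and hence no eight-electron alternative, 3-methoxy-2-methyl-5-(2-phenylethyl)benzene-1,4-diol F3. Methylation (Me2SO4, K2CO3, acetone) gives 1,3,4-trimethoxy-2-methyl-5-(2-phenylethyl)benzene F4. Dehydrogenative homocoupling at its only free ring position (PhI(OCOCF3)2, BF3·OEt2, CH2Cl2, −40 °C) should give 3,3',4,4',6,6'-hexamethoxy-5,5'-dimethyl-2,2'-bis(2-phenylethyl)-1,1'-biphenyl F5, and oxidative demethylation of the para-dimethoxy pairs with (NH4)2Ce(NO3)6 (MeCN/H2O, 0 °C) returns 11.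

2. Step 4. The risk is incomplete second tellurium–lithium exchange, or capture of the second C–Li bond by the cyclobutenone formed in the first addition, instead of the second intermolecular addition. The fallback brings the bridge in as a rigid diyne dianion that cannot reach back; it sets out from 3 and returns at 11. 1,4-Bis(trimethylsilyl)buta-1,3-diyne is converted with MeLi·LiBr (THF, rt) into 1,4-dilithiobuta-1,3-diyne F6, which adds twice to 3 (THF, −78 °C) to give 4,4'-(buta-1,3-diyne-1,4-diyl)bis(4-hydroxy-3-methoxy-2-methylcyclobut-2-en-1-one) F7. Thermolysis (p-xylene, reflux) should give, by twofold Moore rearrangement (enynylketene, diradical, hydrogen transfer), 4,4'-dimethoxy-5,5'-dimethyl-[1,1'-bi(cyclohexa-1,4-dien-1-yl)]-3,3',6,6'-tetrone F8. Its two remaining ring C–H positions are then alkylated with 2-phenylethyl radicals (3-phenylpropanoic acid, AgNO3 cat., (NH4)2S2O8, MeCN/H2O, 70 °C) to reach 11.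

3. Step 6. The risk is base-induced decomposition of the biquinone (deprotonation of the ring-bound CH2 and CH3 groups to quinone methides, redox disproportionation) competing with the substitution. The fallback cleaves the ethers at the arene oxidation level; it sets out from 11 and returns at 12. Reduction with Na2S2O4 (EtOAc/H2O) returns bis-hydroquinone 10. BBr3 (CH2Cl2, −78 °C → rt) should cleave both aryl methyl ethers to 5,5'-dimethyl-2,2'-bis(2-phenylethyl)-[1,1'-biphenyl]-3,3',4,4',6,6'-hexol F9, and exposure to air (EtOAc, pH 7 buffer) should oxidise each 1,2,4-triol ring to the 2-hydroxy-1,4-quinone, giving 12.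

**Further compounds**

F1 | step 5 | 2-lithio-4-phenylbut-1-ene | [Li]C(=C)CCc1ccccc1
F2 | step 5 | 4-hydroxy-3-methoxy-2-methyl-4-(4-phenylbut-1-en-2-yl)cyclobut-2-en-1-one (racemic) | CC1=C(OC)C(O)(C(=C)CCc2ccccc2)C1=O
F3 | step 5 | 3-methoxy-2-methyl-5-(2-phenylethyl)benzene-1,4-diol | COc1c(C)c(O)cc(CCc2ccccc2)c1O
F4 | step 5 | 1,3,4-trimethoxy-2-methyl-5-(2-phenylethyl)benzene | COc1cc(CCc2ccccc2)c(OC)c(OC)c1C
F5 | step 5 | 3,3',4,4',6,6'-hexamethoxy-5,5'-dimethyl-2,2'-bis(2-phenylethyl)-1,1'-biphenyl | COc1c(C)c(OC)c(OC)c(CCc2ccccc2)c1-c1c(OC)c(C)c(OC)c(OC)c1CCc1ccccc1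
F6 | step 4 | 1,4-dilithiobuta-1,3-diyne | [Li]C#CC#C[Li]
F7 | step 4 | 4,4'-(buta-1,3-diyne-1,4-diyl)bis(4-hydroxy-3-methoxy-2-methylcyclobut-2-en-1-one), mixture of diastereomers | CC1=C(OC)C(O)(C#CC#CC2(O)C(OC)=C(C)C2=O)C1=O
F8 | step 4 | 4,4'-dimethoxy-5,5'-dimethyl-[1,1'-bi(cyclohexa-1,4-dien-1-yl)]-3,3',6,6'-tetrone | COC1=C(C)C(=O)C(C2=CC(=O)C(OC)=C(C)C2=O)=CC1=O
F9 | step 6 | 5,5'-dimethyl-2,2'-bis(2-phenylethyl)-[1,1'-biphenyl]-3,3',4,4',6,6'-hexol | Cc1c(O)c(O)c(CCc2ccccc2)c(-c2c(O)c(C)c(O)c(O)c2CCc2ccccc2)c1O
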